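In Wednesday's run, c(isomer of the product)/c(target) stands at 0.344 at its last reading, and this number, the ceiling ratio, sets the limit for the warm flask below. Sunday's last reading gives a similar 0.375.

| flask | starting material | coupling partner | temperature | remark | time |
|---|---|---|---|---|---|
| Sunday's | 14 mM | 0.95 equiv | 6 °C | run made earlier |  |
| Wednesday's | 22 mM | 0.95 equiv | 20 °C | run made earlier |  |
| ochre | 10 mM | 0.950 equiv | 0 °C |  | 30 min |
| teal | 10 mM | 0.950 equiv | 25 °C |  | 30 min |

| run | time / min | target / % | isomer of the product / % | starting material / % |
|---|---|---|---|---|
| Sunday's | 5.00 | 6.7 | 1.5 | 91.8 |
| Sunday's | 12.0 | 13.1 | 1.9 | 83.4 |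
| Sunday's | 25.0 | 21.4 | 7.4 | 71.4 |
| Sunday's | 40.0 | 27.5 | 10.3 | 62.3 |
| Wednesday's | 1.00 | 6.7 | 1.3 | 92.7 |
| Wednesday's | 2.00 | 13.7 | 0.6 | 86.5 |
| Wednesday's | 6.00 | 26.3 | 5.8 | 67.1 |
| Wednesday's | 15.0 | 39.2 | 13.5 | 44.8 |

(standard deviation of a reading: 1 percentage point)

- the numbers in the tables scatter by 1 percentage point (one standard deviation)
- steps that have been proposed: starting material + coupling partner -> target; starting material -> decomposition product; target <-> isomer of the product

* the flask that comes out highest in share of target in all that became target or isomer of the product, or "all alike" when all lie within 1.5 percentage points (ochre / teal / all alike)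
* share of target in all that became target or isomer of the product, ochre
* share of target in all that became target or isomer of the product, teal

A bench rule comes first. If target is made at a steady pace, its curve can be replaced by its mean: the pool of target and isomer has a mean age of half the elapsed time. While the back step is small, the ratio is then a clock rate times that age, and this product is the age number. Sunday's reading at 25.0 min gives a clock rate of 0.0277 /min, and Wednesday's at 6.00 min gives 0.0735 /min. But at 15.0 min the rule predicts 0.551 for Wednesday's run, 1.60 times the reading. The rule's border at 20 °C therefore lies where the age number reaches the ceiling ratio, and beyond it the share follows the reversible step, as in thermodynamic against kinetic control.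

Scaling the clock geometrically with temperature gives 0.0182 /min for ochre, so its age number is 0.273. The ceiling ratio is a reading at 20 °C, not a limit for ochre at 0 °C, but Sunday's colder run already reached a ratio of 0.375, more than ochre's age number. This reckoning therefore keeps the rule for ochre and puts its share at 78.6 %. Averaging over ages instead of using the mean age gives 77.1 %, so the replacement costs little. Teal is hotter than Wednesday's run, and the clock rose with temperature. Even Wednesday's clock gives teal an age number of 1.10, past the border. Taking the ceiling ratio over unchanged, teal's share is 74.4 %.

The forecast names ochre as highest, with 82 % for ochre and 63 % for teal, and notes that “The Wednesday run flattens, which suggests reversal”. The reckoning here agrees on the order but differs on both shares.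

The flask gives ochre as highest, with 84.6 % for ochre and 74.7 % for teal.

    starting material + coupling partner → target, rate k1*[starting material]^1.5*[coupling partner]^0.5 (k = 0.0110 /M/s, Ea = 59.0 kJ/mol)
    starting material → decomposition product (k = 5.30 × 10⁻⁷ /s, Ea = 99.0 kJ/mol)
    target ⇌ isomer of the product (K = 0.870, k = 2.10 × 10⁻⁴ /s, Ea = 75.0 kJ/mol, ΔH = −25.0 kJ/mol)
    (constants at 0 °C)

Teal's target and isomer relax with a half-life of 0.886 min, short against 30 min, while target is still made 3.67 times faster than it is used up. The neighbour repeats teal with 6.0 mM of starting material, at the same temperature and time. Its age number and ceiling ratio are therefore unchanged, and the reckoning again gives 74.4 %. That flask holds 48.1 % starting material, 37.0 % target and 12.4 % isomer of the product, a share of 74.9 %.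

(The earlier runs and the new flask come from a simulation on assumed constants; noise was put on by code.)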